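**Retrosynthetic overview**

1. Feature: in unit 1 (top epicatechin) ring C is O1–C2–C3–C4 fused to ring A at C4a/C8a, and C4 carries C8 of unit 2. Ring A with C4 is therefore a latent ortho-quinone methide (O1=C8a–C4a=C4), and C2–C3 a latent Z-alkene whose C3–O is carried as C3–Si.
2. Last disconnections: all benzyl ethers (hydrogenolysis), then C3–OH of unit 1 back to C3–Si (Tamao oxidation, retention).
3. Key disconnection: C3–C4 and O1–C2 of unit 1, by hetero-Diels–Alder reaction of the quinone methide from a trimer carbinol with a Z-β-silylstyrene. Ring C of unit 1 is the only ring made in the route and is made last.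
4. Trimer carbinol: the C8(unit 2)–CH(OH) bond, from the C8 aryllithium of an 8-bromo trimer and an O-allyl-protected 4,6-bis(benzyloxy)salicylaldehyde.
5. 8-Bromo trimer: two known flavan-4-yl cation couplings (C4–C8 bonds; unit 3 onto unit 4, then bromo-capped unit 2 onto the dimer) from benzylated (−)-epicatechin and (+)-catechin, which supply all other rings.

Key step: step 16

Remark: units are numbered 1 (top epicatechin) to 4 (terminal catechin), with flavan numbering inside each unit. TRIP is 3,3′-bis(2,4,6-triisopropylphenyl)-1,1′-binaphthyl-2,2′-diyl hydrogen phosphate.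
Assumption: which antipode of the chiral phosphoric acid is matched with the chiral trimer cannot be read from the structure; it is to be established on the first run, and the reasoning is unchanged whichever it proves to be.

**Route**

Step 1
Reactants: 1 (+)-catechin
Product: 2 5,7,3′,4′-tetra-O-benzyl-(+)-catechin
Conditions: BnBr (4.4 equiv), K2CO3, DMF, 0 °C → rt
Reagents that add atoms: benzyl bromide, BrCc1ccccc1
Why: Williamson etherification with a carbonate base alkylates only the four phenols and leaves the secondary 3-OH and the C2/C3 stereocentres untouched.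

Step 2
Reactants: 2 5,7,3′,4′-tetra-O-benzyl-(+)-catechin
Product: 3 3,5,7,3′,4′-penta-O-benzyl-(+)-catechin
Conditions: NaH, BnBr, DMF, 0 °C → rt
Reagents that add atoms: benzyl bromide, BrCc1ccccc1
Why: A second Williamson etherification through the sodium alkoxide caps the only remaining acidic proton before the later Lewis acid and organolithium steps.

Step 3
Reactants: 4 (−)-epicatechin
Product: 5 5,7,3′,4′-tetra-O-benzyl-(−)-epicatechin
Conditions: BnBr (4.4 equiv), K2CO3, DMF, 0 °C → rt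
Reagents that add atoms: benzyl bromide, BrCc1ccccc1
Why: Williamson etherification of the four phenols under mild base, as in step 1, keeps the 2,3-cis stereocentres intact.

Step 4
Reactants: 5 5,7,3′,4′-tetra-O-benzyl-(−)-epicatechin
Product: 6 5,7,3′,4′-tetra-O-benzyl-4β-(2-ethoxyethoxy)epicatechin
Conditions: DDQ, 2-ethoxyethanol, CH2Cl2, rt
Reagents that add atoms: 2-ethoxyethanol, CCOCCO
Why: DDQ benzylic oxidation removes hydride from C4 next to the electron-rich ring A and the cation is trapped by the alcohol anti to the axial 3-OH, giving the 4β (3,4-trans) ether, whose C4 configuration is not carried into the target.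

Step 5
Reactants: 6 5,7,3′,4′-tetra-O-benzyl-4β-(2-ethoxyethoxy)epicatechin
Product: 7 3,5,7,3′,4′-penta-O-benzyl-4β-(2-ethoxyethoxy)epicatechin
Conditions: NaH, BnBr, DMF, 0 °C → rt
Reagents that add atoms: benzyl bromide, BrCc1ccccc1
Why: Williamson benzylation of the 3-OH is compatible with the base-stable C4 ether and gives the electrophile for unit 3.

Step 6
Reactants: 7 3,5,7,3′,4′-penta-O-benzyl-4β-(2-ethoxyethoxy)epicatechin
Product: 8 8-bromo-3,5,7,3′,4′-penta-O-benzyl-4β-(2-ethoxyethoxy)epicatechin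
Conditions: NBS (1.0 equiv), CH2Cl2, −78 → 0 °C, dark
Reagents that add atoms: N-bromosuccinimide, O=C1CCC(=O)N1Br
Why: Electrophilic aromatic bromination of benzylated flavan-3-ols goes to C8 of ring A, and here C6 is further shielded by the 5-benzyloxy group buttressed by the C4 substituent; the bromine later blocks self-condensation and serves as the lithiation handle.

Step 7
Reactants: 3 3,5,7,3′,4′-penta-O-benzyl-(+)-catechin; 7 3,5,7,3′,4′-penta-O-benzyl-4β-(2-ethoxyethoxy)epicatechin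
Product: 9 deca-O-benzyl epicatechin-(4β→8)-catechin (units 3 and 4)
Conditions: 3 (3 equiv), TMSOTf (0.1 equiv), CH2Cl2, −78 °C; Et3N
Reagents that add atoms: none
Why: Friedel–Crafts-type flavan-4-yl cation coupling in which TMSOTf ionises the C4 ether and C8 of 3 attacks the cation anti to the axial 3-benzyloxy group, setting C4 of unit 3 as 4β (3,4-trans), while the excess nucleophile suppresses self-condensation of 7.

Step 8
Reactants: 9 deca-O-benzyl epicatechin-(4β→8)-catechin; 8 8-bromo-3,5,7,3′,4′-penta-O-benzyl-4β-(2-ethoxyethoxy)epicatechin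
Product: 10 pentadeca-O-benzyl 8-bromoepicatechin-(4β→8)-epicatechin-(4β→8)-catechin (units 2 to 4)
Conditions: TMSOTf (0.2 equiv), CH2Cl2, −78 → −40 °C; Et3N
Reagents that add atoms: none
Why: The same flavan-4-yl cation coupling, now equimolar because the 8-bromo cap prevents self-coupling, should place the cation on C8 of unit 3 (the most nucleophilic free position, as in known dimer-plus-monomer condensations to linear trimers) anti to the 3-benzyloxy group, setting C4 of unit 2 as 4β.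

Step 9
Reactants: 11 2,4,6-trihydroxybenzaldehyde
Product: 12 2,4-bis(benzyloxy)-6-hydroxybenzaldehyde
Conditions: BnBr (2.0 equiv), K2CO3, DMF, 0 °C → rt
Reagents that add atoms: benzyl bromide, BrCc1ccccc1
Why: Regioselective Williamson etherification, in which the para hydroxyl and one ortho hydroxyl are alkylated while the last ortho hydroxyl is held in a hydrogen bond to the aldehyde and resists the second equivalent.

Step 10
Reactants: 12 2,4-bis(benzyloxy)-6-hydroxybenzaldehyde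
Product: 13 2-(allyloxy)-4,6-bis(benzyloxy)benzaldehyde
Conditions: allyl bromide, K2CO3, DMF, 60 °C
Reagents that add atoms: allyl bromide, C=CCBr
Why: Williamson allylation of the hydrogen-bonded phenol at higher temperature installs a group that is inert to aryllithiums and removable without acid.

Step 11
Reactants: 10 pentadeca-O-benzyl 8-bromo trimer; 13 2-(allyloxy)-4,6-bis(benzyloxy)benzaldehyde
Product: 15 trimer carbinol allyl ether (both carbinol epimers), via aryllithium 14 (not isolated)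
Conditions: n-BuLi, THF, −78 °C; then 13, −78 → −40 °C; H2O
Reagents that add atoms: none
Why: Bromine–lithium exchange at C8 of unit 2 outruns deprotonation at −78 °C and the di-ortho-oxygenated aryllithium adds to the aldehyde (1,2-addition, as in the union of 2,6-dialkoxyphenyllithiums with 2,6-dialkoxybenzaldehydes), the unselective carbinol centre being of no consequence because it becomes planar in step 16.

Step 12
Reactants: 15 trimer carbinol allyl ether
Product: 16 trimer carbinol with free ortho phenol (both carbinol epimers)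
Conditions: Pd(PPh3)4 (5 mol%), morpholine, THF, rt
Reagents that add atoms: none
Why: Tsuji–Trost deallylation, in which zerovalent palladium ionises the aryl allyl ether and morpholine captures the allyl group, frees the phenol under non-acidic conditions that leave the acid-labile benzhydrol and the benzyl ethers intact.

Step 13
Reactants: 17 3,4-bis(benzyloxy)benzaldehyde
Product: 18 1,2-bis(benzyloxy)-4-ethynylbenzene
Conditions: dimethyl (1-diazo-2-oxopropyl)phosphonate, K2CO3, MeOH/THF, rt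
Reagents that add atoms: dimethyl (1-diazo-2-oxopropyl)phosphonate, COP(=O)(OC)C(=[N+]=[N-])C(C)=O
Why: Seyferth–Gilbert homologation with the Ohira–Bestmann reagent converts the aldehyde through a diazoalkene and 1,2-hydrogen shift into the terminal alkyne under conditions that benzyl ethers tolerate.

Step 14
Reactants: 18 1,2-bis(benzyloxy)-4-ethynylbenzene
Product: 20 benzyl{[3,4-bis(benzyloxy)phenyl]ethynyl}dimethylsilane, via lithium acetylide 19 (not isolated)
Conditions: n-BuLi, THF, −78 °C; then BnMe2SiCl, −78 °C → rt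
Reagents that add atoms: benzylchlorodimethylsilane, C[Si](C)(Cl)Cc1ccccc1
Why: Deprotonation of the terminal alkyne and substitution at silicon by the acetylide is a standard alkynylsilane synthesis.

Step 15
Reactants: 20 benzyl{[3,4-bis(benzyloxy)phenyl]ethynyl}dimethylsilane
Product: 21 (Z)-benzyl{2-[3,4-bis(benzyloxy)phenyl]vinyl}dimethylsilane
Conditions: H2 (1 atm), Pd/CaCO3 poisoned with Pb(OAc)2, quinoline, EtOAc, rt
Reagents that add atoms: none
Why: Lindlar-type semi-hydrogenation delivers both hydrogens to one face of the alkyne on the poisoned palladium surface and stops at the Z-alkene, and the poisoned catalyst spares the aryl benzyl ethers and the benzyl–silicon bond.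

Step 16
Reactants: 16 trimer carbinol with free ortho phenol; 21 (Z)-benzyl{2-[3,4-bis(benzyloxy)phenyl]vinyl}dimethylsilane
Product: 23 nonadeca-O-benzyl tetramer with a benzyldimethylsilyl group on C3 of unit 1 (2,3-cis and 3,4-trans), via ortho-quinone methide 22 (not isolated)
Conditions: TRIP (20 mol%, matched enantiomer giving the 4β adduct), 21 (3 equiv), 5 Å MS, toluene, −20 °C → rt
Reagents that add atoms: none
Why: Proposed new method: TRIP ionises the benzhydrol of 16, which lies between two 2,4,6-trioxygenated rings, with loss of water to the hydrogen-bonded ortho-quinone methide 22 (O=C8a–C4a=C4 of the future unit 1), an electron-poor oxadiene whose C4 is attacked by the silicon-bearing carbon of 21 because the charge then builds at C2, benzylic to the 3,4-bis(benzyloxy)phenyl ring and β to silicon, and the ring A oxygen closes O1–C2 in the same asynchronous event. The closest known reaction type is the Brønsted acid-catalysed inverse-electron-demand hetero-Diels–Alder reaction of ortho-quinone methides from ortho-hydroxybenzhydrols with electron-rich styrenes to give 2,4-diarylchromans; a β-silylstyrene has not been used as the 2π partner. Ring C of unit 1 closes in the [4+2] mode, C3–C4 and O1–C2 forming suprafacially on both components. The 2,3-cis relation (C2 aryl and C3 silicon) is the Z geometry of 21, held through the asynchronous stage by hyperconjugation of the C3–Si bond with the developing C2 cation, which the oxygen captures anti to silicon. The 3,4-trans relation needs the exo arrangement, in which the silyl group points away from the twisted, di-ortho-substituted ring A of unit 2 on C4 (anti across the forming C3–C4 bond) and only H-3 faces it, and the absolute sense (C4 aryl β) needs one face of the methide, for which the phosphate bound at the methide oxygen and the adjacent chiral unit 2 are relied on. The chemoselectivity needed, ring closure instead of loss of silicon from the β-silyl cation (ipso-vinylation), is secured by the intramolecular oxygen, the bulky weakly nucleophilic phosphate and the molecular sieves that remove water.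

Step 17
Reactants: 23 nonadeca-O-benzyl C3-silyl tetramer
Product: 25 nonadeca-O-benzyl epicatechin-(4β→8)-epicatechin-(4β→8)-epicatechin-(4β→8)-catechin with free 3-OH on unit 1, via silanol 24 (not isolated)
Conditions: TBAF, THF, 0 °C → rt; then KHCO3, 30% H2O2, MeOH/THF, rt → 40 °C
Reagents that add atoms: hydrogen peroxide, OO
Why: Tamao–Fleming oxidation, in which fluoride cleaves the benzyl–silicon bond to silanol 24 and hydroperoxide on silicon triggers migration of C3 from silicon to oxygen with retention, so the C3–O bond takes the α (2,3-cis, 3,4-trans) configuration of the C–Si bond, while the axial silicon has no anti-periplanar C2–O1 bond for β-elimination.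

Step 18
Reactants: 25 nonadeca-O-benzyl epicatechin-(4β→8)-epicatechin-(4β→8)-epicatechin-(4β→8)-catechin
Product: 26 epicatechin-(4β→8)-epicatechin-(4β→8)-epicatechin-(4β→8)-catechin, the target tetramer
Conditions: H2 (1 atm), Pd(OH)2/C, THF/MeOH/H2O, rt
Reagents that add atoms: none
Why: Hydrogenolysis of the nineteen benzyl ethers over Pd(OH)2/C at room temperature is the standard final step for benzylated procyanidins and leaves the interflavan C4–C8 bonds and the benzylic C2–O1 bonds intact.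

**Compound list**

1 | (+)-catechin, (2R,3S) | Oc1cc(O)c2c(c1)O[C@H](c1ccc(O)c(O)c1)[C@@H](O)C2 | starting material
2 | 5,7,3′,4′-tetra-O-benzyl-(+)-catechin (free 3-OH) | c3ccccc3COc1cc(OCc3ccccc3)c2c(c1)O[C@H](c1ccc(OCc3ccccc3)c(OCc3ccccc3)c1)[C@@H](O)C2 | intermediate
3 | 3,5,7,3′,4′-penta-O-benzyl-(+)-catechin | c3ccccc3COc1cc(OCc3ccccc3)c2c(c1)O[C@H](c1ccc(OCc3ccccc3)c(OCc3ccccc3)c1)[C@@H](OCc3ccccc3)C2 | intermediate
4 | (−)-epicatechin, (2R,3R) | Oc1cc(O)c2c(c1)O[C@H](c1ccc(O)c(O)c1)[C@H](O)C2 | starting material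
5 | 5,7,3′,4′-tetra-O-benzyl-(−)-epicatechin (free 3-OH) | c3ccccc3COc1cc(OCc3ccccc3)c2c(c1)O[C@H](c1ccc(OCc3ccccc3)c(OCc3ccccc3)c1)[C@H](O)C2 | intermediate
6 | 5,7,3′,4′-tetra-O-benzyl-4β-(2-ethoxyethoxy)epicatechin (2,3-cis, 3,4-trans, free 3-OH) | c3ccccc3COc1cc(OCc3ccccc3)c2c(c1)O[C@H](c1ccc(OCc3ccccc3)c(OCc3ccccc3)c1)[C@H](O)[C@H]2OCCOCC | intermediate
7 | 3,5,7,3′,4′-penta-O-benzyl-4β-(2-ethoxyethoxy)epicatechin | c3ccccc3COc1cc(OCc3ccccc3)c2c(c1)O[C@H](c1ccc(OCc3ccccc3)c(OCc3ccccc3)c1)[C@H](OCc3ccccc3)[C@H]2OCCOCC | intermediate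
8 | 8-bromo-3,5,7,3′,4′-penta-O-benzyl-4β-(2-ethoxyethoxy)epicatechin | Brc1c(OCc3ccccc3)cc(OCc3ccccc3)c2c1O[C@H](c1ccc(OCc3ccccc3)c(OCc3ccccc3)c1)[C@H](OCc3ccccc3)[C@H]2OCCOCC | intermediate
9 | deca-O-benzyl epicatechin-(4β→8)-catechin (units 3 and 4) | c3ccccc3COc1cc(OCc3ccccc3)c2c(c1)O[C@H](c1ccc(OCc3ccccc3)c(OCc3ccccc3)c1)[C@H](OCc3ccccc3)[C@H]2c1c(OCc3ccccc3)cc(OCc3ccccc3)c2c1O[C@H](c1ccc(OCc3ccccc3)c(OCc3ccccc3)c1)[C@@H](OCc3ccccc3)C2 | intermediate
10 | pentadeca-O-benzyl 8-bromoepicatechin-(4β→8)-epicatechin-(4β→8)-catechin (Br on C8 of unit 2) | Brc1c(OCc3ccccc3)cc(OCc3ccccc3)c2c1O[C@H](c1ccc(OCc3ccccc3)c(OCc3ccccc3)c1)[C@H](OCc3ccccc3)[C@H]2c1c(OCc3ccccc3)cc(OCc3ccccc3)c2c1O[C@H](c1ccc(OCc3ccccc3)c(OCc3ccccc3)c1)[C@H](OCc3ccccc3)[C@H]2c1c(OCc3ccccc3)cc(OCc3ccccc3)c2c1O[C@H](c1ccc(OCc3ccccc3)c(OCc3ccccc3)c1)[C@@H](OCc3ccccc3)C2 | intermediate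
11 | 2,4,6-trihydroxybenzaldehyde | O=Cc1c(O)cc(O)cc1O | starting material
12 | 2,4-bis(benzyloxy)-6-hydroxybenzaldehyde | O=Cc1c(O)cc(OCc2ccccc2)cc1OCc1ccccc1 | intermediate
13 | 2-(allyloxy)-4,6-bis(benzyloxy)benzaldehyde | O=Cc1c(OCC=C)cc(OCc2ccccc2)cc1OCc1ccccc1 | intermediate
14 | perbenzylated trimer lithiated at C8 of unit 2 (not isolated) | [Li]c1c(OCc3ccccc3)cc(OCc3ccccc3)c2c1O[C@H](c1ccc(OCc3ccccc3)c(OCc3ccccc3)c1)[C@H](OCc3ccccc3)[C@H]2c1c(OCc3ccccc3)cc(OCc3ccccc3)c2c1O[C@H](c1ccc(OCc3ccccc3)c(OCc3ccccc3)c1)[C@H](OCc3ccccc3)[C@H]2c1c(OCc3ccccc3)cc(OCc3ccccc3)c2c1O[C@H](c1ccc(OCc3ccccc3)c(OCc3ccccc3)c1)[C@@H](OCc3ccccc3)C2 | intermediate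
15 | [2-(allyloxy)-4,6-bis(benzyloxy)phenyl] carbinol on C8 of unit 2 of the perbenzylated trimer, both carbinol epimers | C=CCOc1cc(OCc3ccccc3)cc(OCc3ccccc3)c1C(O)c1c(OCc3ccccc3)cc(OCc3ccccc3)c2c1O[C@H](c1ccc(OCc3ccccc3)c(OCc3ccccc3)c1)[C@H](OCc3ccccc3)[C@H]2c1c(OCc3ccccc3)cc(OCc3ccccc3)c2c1O[C@H](c1ccc(OCc3ccccc3)c(OCc3ccccc3)c1)[C@H](OCc3ccccc3)[C@H]2c1c(OCc3ccccc3)cc(OCc3ccccc3)c2c1O[C@H](c1ccc(OCc3ccccc3)c(OCc3ccccc3)c1)[C@@H](OCc3ccccc3)C2 | intermediate
16 | [2-hydroxy-4,6-bis(benzyloxy)phenyl] carbinol on C8 of unit 2 of the perbenzylated trimer, both carbinol epimers | Oc1cc(OCc3ccccc3)cc(OCc3ccccc3)c1C(O)c1c(OCc3ccccc3)cc(OCc3ccccc3)c2c1O[C@H](c1ccc(OCc3ccccc3)c(OCc3ccccc3)c1)[C@H](OCc3ccccc3)[C@H]2c1c(OCc3ccccc3)cc(OCc3ccccc3)c2c1O[C@H](c1ccc(OCc3ccccc3)c(OCc3ccccc3)c1)[C@H](OCc3ccccc3)[C@H]2c1c(OCc3ccccc3)cc(OCc3ccccc3)c2c1O[C@H](c1ccc(OCc3ccccc3)c(OCc3ccccc3)c1)[C@@H](OCc3ccccc3)C2 | intermediate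
17 | 3,4-bis(benzyloxy)benzaldehyde | O=Cc1ccc(OCc2ccccc2)c(OCc2ccccc2)c1 | starting material
18 | 1,2-bis(benzyloxy)-4-ethynylbenzene | C#Cc1ccc(OCc2ccccc2)c(OCc2ccccc2)c1 | intermediate
19 | lithium [3,4-bis(benzyloxy)phenyl]acetylide (not isolated) | [Li]C#Cc1ccc(OCc2ccccc2)c(OCc2ccccc2)c1 | intermediate
20 | benzyl{[3,4-bis(benzyloxy)phenyl]ethynyl}dimethylsilane | C[Si](C)(Cc1ccccc1)C#Cc1ccc(OCc2ccccc2)c(OCc2ccccc2)c1 | intermediate
21 | (Z)-benzyl{2-[3,4-bis(benzyloxy)phenyl]vinyl}dimethylsilane | C[Si](C)(Cc1ccccc1)/C=C\c1ccc(OCc2ccccc2)c(OCc2ccccc2)c1 | intermediate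
22 | 3,5-bis(benzyloxy)-6-(arylmethylidene)cyclohexa-2,4-dienone, the ortho-quinone methide with the perbenzylated trimer C8 as aryl (not isolated) | O=C1C=C(OCc3ccccc3)C=C(OCc3ccccc3)C1=Cc1c(OCc3ccccc3)cc(OCc3ccccc3)c2c1O[C@H](c1ccc(OCc3ccccc3)c(OCc3ccccc3)c1)[C@H](OCc3ccccc3)[C@H]2c1c(OCc3ccccc3)cc(OCc3ccccc3)c2c1O[C@H](c1ccc(OCc3ccccc3)c(OCc3ccccc3)c1)[C@H](OCc3ccccc3)[C@H]2c1c(OCc3ccccc3)cc(OCc3ccccc3)c2c1O[C@H](c1ccc(OCc3ccccc3)c(OCc3ccccc3)c1)[C@@H](OCc3ccccc3)C2 | intermediate
23 | nonadeca-O-benzyl tetramer with benzyldimethylsilyl on C3 of unit 1 (C2 aryl α, C3 silyl α, C4 aryl β) | c3ccccc3COc1cc(OCc3ccccc3)c2c(c1)O[C@H](c1ccc(OCc3ccccc3)c(OCc3ccccc3)c1)[C@H]([Si](C)(C)Cc3ccccc3)[C@H]2c1c(OCc3ccccc3)cc(OCc3ccccc3)c2c1O[C@H](c1ccc(OCc3ccccc3)c(OCc3ccccc3)c1)[C@H](OCc3ccccc3)[C@H]2c1c(OCc3ccccc3)cc(OCc3ccccc3)c2c1O[C@H](c1ccc(OCc3ccccc3)c(OCc3ccccc3)c1)[C@H](OCc3ccccc3)[C@H]2c1c(OCc3ccccc3)cc(OCc3ccccc3)c2c1O[C@H](c1ccc(OCc3ccccc3)c(OCc3ccccc3)c1)[C@@H](OCc3ccccc3)C2 | intermediate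
24 | nonadeca-O-benzyl tetramer with hydroxydimethylsilyl on C3 of unit 1 (not isolated) | c3ccccc3COc1cc(OCc3ccccc3)c2c(c1)O[C@H](c1ccc(OCc3ccccc3)c(OCc3ccccc3)c1)[C@H]([Si](C)(C)O)[C@H]2c1c(OCc3ccccc3)cc(OCc3ccccc3)c2c1O[C@H](c1ccc(OCc3ccccc3)c(OCc3ccccc3)c1)[C@H](OCc3ccccc3)[C@H]2c1c(OCc3ccccc3)cc(OCc3ccccc3)c2c1O[C@H](c1ccc(OCc3ccccc3)c(OCc3ccccc3)c1)[C@H](OCc3ccccc3)[C@H]2c1c(OCc3ccccc3)cc(OCc3ccccc3)c2c1O[C@H](c1ccc(OCc3ccccc3)c(OCc3ccccc3)c1)[C@@H](OCc3ccccc3)C2 | intermediate
25 | nonadeca-O-benzyl epicatechin-(4β→8)-epicatechin-(4β→8)-epicatechin-(4β→8)-catechin (free 3-OH on unit 1) | c3ccccc3COc1cc(OCc3ccccc3)c2c(c1)O[C@H](c1ccc(OCc3ccccc3)c(OCc3ccccc3)c1)[C@H](O)[C@H]2c1c(OCc3ccccc3)cc(OCc3ccccc3)c2c1O[C@H](c1ccc(OCc3ccccc3)c(OCc3ccccc3)c1)[C@H](OCc3ccccc3)[C@H]2c1c(OCc3ccccc3)cc(OCc3ccccc3)c2c1O[C@H](c1ccc(OCc3ccccc3)c(OCc3ccccc3)c1)[C@H](OCc3ccccc3)[C@H]2c1c(OCc3ccccc3)cc(OCc3ccccc3)c2c1O[C@H](c1ccc(OCc3ccccc3)c(OCc3ccccc3)c1)[C@@H](OCc3ccccc3)C2 | intermediate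
26 | epicatechin-(4β→8)-epicatechin-(4β→8)-epicatechin-(4β→8)-catechin, the target arecatannin tetramer | Oc1cc(O)c2c(c1)O[C@H](c1ccc(O)c(O)c1)[C@H](O)[C@H]2c1c(O)cc(O)c2c1O[C@H](c1ccc(O)c(O)c1)[C@H](O)[C@H]2c1c(O)cc(O)c2c1O[C@H](c1ccc(O)c(O)c1)[C@H](O)[C@H]2c1c(O)cc(O)c2c1O[C@H](c1ccc(O)c(O)c1)[C@@H](O)C2 | target

**Step count and risks**

Total step count: 18. Longest linear sequence: 10 steps (steps 3, 4, 5, 6, 8, 11, 12, 16, 17, 18, from (−)-epicatechin).

Steps most likely to fail: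

Step 16. The strongly stabilised and sterically shielded methide may react too slowly with the alkene, the silyl group may be lost from the β-silyl cation so that vinylation replaces annulation, or the exo and facial selectivity may be poor. The fallback joins unit 1 by the known flavan-4-yl cation coupling. It sets out from bromide 10: bromine–lithium exchange (n-BuLi, THF, −78 °C) and quenching with water would give pentadeca-O-benzyl epicatechin-(4β→8)-epicatechin-(4β→8)-catechin F1, which has a free C8 on unit 2. Coupling of F1 with the bromo-capped electrophile 8 under TMSOTf in CH2Cl2 at low temperature (the reaction type of steps 7 and 8) would give the 8-bromo eicosa-O-benzyl tetramer F2, with the new C4–C8 bond anti to the 3-benzyloxy group. Hydrogenolysis of F2 over Pd(OH)2/C with Et3N would remove the twenty benzyl ethers and the aryl bromide together and come back to the route at target 26.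

Step 17. The pentacoordinate silicate may expel the O1 phenoxide by β-elimination and open ring C, or the hindered C3–Si bond may fail to migrate. The fallback replaces silicon by boron, whose oxidation at C3 next to O1 has a close parallel in the hydroboration–oxidation of flav-3-enes to flavan-3-ols. It sets out from alkyne 18: trans-hydroboration with pinacolborane, [Rh(cod)Cl]2, P(i-Pr)3 and Et3N would give (Z)-2-{2-[3,4-bis(benzyloxy)phenyl]vinyl}-4,4,5,5-tetramethyl-1,3,2-dioxaborolane F3. Cycloaddition of F3 with 16 under the conditions of step 16, which is as untested for the boronate as it is for the silane, would give the nonadeca-O-benzyl tetramer with a pinacolboryl group on C3 of unit 1 F4. Oxidation of F4 with NaBO3·4H2O in THF/H2O, with retention, would come back to the route at 25.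

Step 11. The addition of a di-ortho-substituted aryllithium to a di-ortho-substituted aldehyde may stall, so that the aryllithium is protonated, or the very electron-rich benzhydrol may ionise during isolation. The fallback reverses the polarity so that the cheap partner can be used in excess. It sets out from bromide 10: bromine–lithium exchange and formylation with DMF would give the perbenzylated trimer C8-carbaldehyde F5. Ortho-selective hydroxyalkylation of 3,5-bis(benzyloxy)phenol, as its bromomagnesium phenoxide (EtMgBr, CH2Cl2/toluene, rt), with F5 would give the free-phenol carbinol directly and come back to the route at 16, without the allyl ether.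

Further compounds
F1 | step 16 | pentadeca-O-benzyl epicatechin-(4β→8)-epicatechin-(4β→8)-catechin (H on C8 of unit 2) | c3ccccc3COc1cc(OCc3ccccc3)c2c(c1)O[C@H](c1ccc(OCc3ccccc3)c(OCc3ccccc3)c1)[C@H](OCc3ccccc3)[C@H]2c1c(OCc3ccccc3)cc(OCc3ccccc3)c2c1O[C@H](c1ccc(OCc3ccccc3)c(OCc3ccccc3)c1)[C@H](OCc3ccccc3)[C@H]2c1c(OCc3ccccc3)cc(OCc3ccccc3)c2c1O[C@H](c1ccc(OCc3ccccc3)c(OCc3ccccc3)c1)[C@@H](OCc3ccccc3)C2
F2 | step 16 | eicosa-O-benzyl 8-bromoepicatechin-(4β→8)-epicatechin-(4β→8)-epicatechin-(4β→8)-catechin | Brc1c(OCc3ccccc3)cc(OCc3ccccc3)c2c1O[C@H](c1ccc(OCc3ccccc3)c(OCc3ccccc3)c1)[C@H](OCc3ccccc3)[C@H]2c1c(OCc3ccccc3)cc(OCc3ccccc3)c2c1O[C@H](c1ccc(OCc3ccccc3)c(OCc3ccccc3)c1)[C@H](OCc3ccccc3)[C@H]2c1c(OCc3ccccc3)cc(OCc3ccccc3)c2c1O[C@H](c1ccc(OCc3ccccc3)c(OCc3ccccc3)c1)[C@H](OCc3ccccc3)[C@H]2c1c(OCc3ccccc3)cc(OCc3ccccc3)c2c1O[C@H](c1ccc(OCc3ccccc3)c(OCc3ccccc3)c1)[C@@H](OCc3ccccc3)C2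
F3 | step 17 | (Z)-2-{2-[3,4-bis(benzyloxy)phenyl]vinyl}-4,4,5,5-tetramethyl-1,3,2-dioxaborolane | CC1(C)OB(/C=C\c2ccc(OCc3ccccc3)c(OCc3ccccc3)c2)OC1(C)C
F4 | step 17 | nonadeca-O-benzyl tetramer with pinacolboryl on C3 of unit 1 (C2 aryl α, C3 boryl α, C4 aryl β) | c3ccccc3COc1cc(OCc3ccccc3)c2c(c1)O[C@H](c1ccc(OCc3ccccc3)c(OCc3ccccc3)c1)[C@H](B4OC(C)(C)C(C)(C)O4)[C@H]2c1c(OCc3ccccc3)cc(OCc3ccccc3)c2c1O[C@H](c1ccc(OCc3ccccc3)c(OCc3ccccc3)c1)[C@H](OCc3ccccc3)[C@H]2c1c(OCc3ccccc3)cc(OCc3ccccc3)c2c1O[C@H](c1ccc(OCc3ccccc3)c(OCc3ccccc3)c1)[C@H](OCc3ccccc3)[C@H]2c1c(OCc3ccccc3)cc(OCc3ccccc3)c2c1O[C@H](c1ccc(OCc3ccccc3)c(OCc3ccccc3)c1)[C@@H](OCc3ccccc3)C2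
F5 | step 11 | perbenzylated trimer with a formyl group on C8 of unit 2 | O=Cc1c(OCc3ccccc3)cc(OCc3ccccc3)c2c1O[C@H](c1ccc(OCc3ccccc3)c(OCc3ccccc3)c1)[C@H](OCc3ccccc3)[C@H]2c1c(OCc3ccccc3)cc(OCc3ccccc3)c2c1O[C@H](c1ccc(OCc3ccccc3)c(OCc3ccccc3)c1)[C@H](OCc3ccccc3)[C@H]2c1c(OCc3ccccc3)cc(OCc3ccccc3)c2c1O[C@H](c1ccc(OCc3ccccc3)c(OCc3ccccc3)c1)[C@@H](OCc3ccccc3)C2
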